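The plan reads the hemiketal ring O2'–C4–C3–C2–C1'–C2' as a benzofuran whose vinylic O–C bond has taken up one carbon, C4. Reductive opening of a 4-oxygenated benzofuran gives a (Z)-2-lithiovinyl phenoxide. Its carbanion (C3) is acylated by the A-ring chromene ester, and the freed phenoxide oxygen closes on the new ketone. One operation thus joins both halves and enlarges the five-membered furan ring to the six-membered pyran ring, isolated as a flavylium salt. It exploits the fact that C4 is bonded to both O2' and C3. Buffered hydration and a catalyst-controlled oxa-Michael addition of the A-ring phenol to C2 then close the 2,6-dioxabicyclo[3.3.1]nonane.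

Key step: step 6

Remark: flavonoid numbering is used (O1, C2, C3, C4, C4a–C8a; primed numbers for the dihydroxyphenyl ring; O2' is the bridging oxygen), and the given SMILES corresponds to (2R,4R).

Step 1
Reactants: 1 5-methoxyresorcinol (3,5-dihydroxyanisole)
Product: 3 2,2,2-trichloro-1-(2,4-dihydroxy-6-methoxyphenyl)ethan-1-one, via ketiminium chloride 2 (not isolated)
Conditions: Cl3CCN, ZnCl2 (cat.), HCl (g), Et2O, 0 °C; then H2O, 60 °C
Reagents that add atoms: trichloroacetonitrile ClC(Cl)(Cl)C#N; water O
Why: Houben–Hoesch acylation, in which the activated nitrile should attack the ring carbon ortho to one hydroxyl and para to the other (two equivalent sites) rather than the more crowded carbon between the hydroxyls, and the iminium salt 2 is hydrolysed to the ketone; no stereocentre is formed.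

Step 2
Reactants: 3 2,2,2-trichloro-1-(2,4-dihydroxy-6-methoxyphenyl)ethan-1-one
Product: 4 methyl 2,4-dihydroxy-6-methoxybenzoate
Conditions: MeOH, Et3N (cat.), rt to 50 °C
Reagents that add atoms: methanol CO
Why: Haloform-type acyl substitution, in which methanol adds to the activated carbonyl and trichloromethanide leaves, so the salicylate should form without touching the free phenols.

Step 3
Reactants: 4 methyl 2,4-dihydroxy-6-methoxybenzoate
Product: 5 methyl 2,4-dihydroxy-6-methoxy-3-(3-methylbut-2-en-1-yl)benzoate
Conditions: prenyl bromide, KOH, H2O–MeOH, 0 °C to rt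
Reagents that add atoms: prenyl bromide CC(C)=CCBr
Why: C-alkylation of the ambident phenoxide in protic medium (C-prenylation of an acylresorcinol), in which the carbon between the two hydroxyl groups is the most nucleophilic site and SN2 attack at the primary carbon keeps the 3,3-dimethylallyl form.

Step 4
Reactants: 5 methyl 2,4-dihydroxy-6-methoxy-3-(3-methylbut-2-en-1-yl)benzoate
Product: 6 methyl 7-hydroxy-5-methoxy-2,2-dimethyl-8-(3-methylbut-2-en-1-yl)-2H-chromene-6-carboxylate
Conditions: 3-methylbut-2-enal, ethylenediammonium diacetate (10 mol %), PhMe, reflux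
Reagents that add atoms: 3-methylbut-2-enal CC(C)=CC=O
Why: Knoevenagel-type condensation at the only free ring carbon, loss of water and oxa-6π electrocyclisation through the adjacent non-chelated hydroxyl allow only one regiochemistry for the 2,2-dimethylchromene, because the other ortho carbon is blocked by the prenyl group.

Step 5
Reactants: 7 benzofuran-4-ol
Product: 8 4-(1-ethoxyethoxy)benzofuran
Conditions: ethyl vinyl ether, PPTS (cat.), CH2Cl2, 0 °C
Reagents that add atoms: ethyl vinyl ether C=COCC
Why: Acid-catalysed addition of the phenol to the enol ether gives a base-stable, very acid-labile acetal (racemic at the acetal carbon, which is lost again in step 6), so no phenoxide hampers electron uptake in the next step.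

Step 6
Reactants: 6 methyl 7-hydroxy-5-methoxy-2,2-dimethyl-8-(3-methylbut-2-en-1-yl)-2H-chromene-6-carboxylate; 8 4-(1-ethoxyethoxy)benzofuran
Product: 12 5-hydroxy-2-[7-hydroxy-5-methoxy-2,2-dimethyl-8-(3-methylbut-2-en-1-yl)-2H-chromen-6-yl]chromenylium tetrafluoroborate, via lithium phenoxide 9 (not isolated), via dilithio (Z)-vinylphenoxide 10 (not isolated), via hemiketal 11 (not isolated)
Conditions: 8, Li powder, DTBB (5 mol %), THF, 0 °C, decant from Li; 6, MeLi (1.0 equiv), THF, −78 °C; combine, −78 to −20 °C; HBF4·OEt2 (4.0 equiv), Et2O, −78 to 0 °C, filter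
Reagents that add atoms: tetrafluoroboric acid diethyl etherate (supplies the counter-ion) [H+].F[B-](F)(F)F
Why: Lithium, with DTBB as electron carrier, transfers two electrons to 8 and breaks the vinylic O–C bond of the furan ring, giving the chelated dilithio species 10 with the cis geometry of the ring retained; its sp2 carbanion (future C3) adds to the ester carbonyl (future C4) of 9, methoxide leaves, and the B-ring phenoxide released in the ring opening adds to the new ketone, so that C4 stands between O2' and C3 in hemiketal 11. Acid then removes the ethoxyethyl acetal and ionises 11 to the aromatic chromenylium salt 12, which should precipitate and keeps the A-ring phenol from adding to C2 without control. The closest known reaction type is the arene-catalysed reductive opening of benzofuran with capture by carbonyl compounds and acid closure to 2H-chromenes, combined with the known acylation of organolithiums by 2,6-dioxygenated benzoates and the known closure of cis-2-hydroxychalcones to flavylium ions. The only ring closed is the pyran ring, by 6-exo-trig addition of the phenoxide oxygen to the ketone, which is possible only from the Z-alkene that the ring opening delivers. No lasting stereocentre arises, since C4 of 11 becomes planar in 12. The step needs cleavage of the O–vinyl rather than the O–aryl or acetal bond (secured by the phenoxide/vinyl anion pair being the best-stabilised fragments), a single addition to the ester (secured by the two ortho oxygen substituents and by internal hemiketal formation) and intact prenyl and chromene alkenes (secured by removing excess lithium before 9 is added and by using only the stoichiometric amount of acid in the cold).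

Step 7
Reactants: 12 5-hydroxy-2-[7-hydroxy-5-methoxy-2,2-dimethyl-8-(3-methylbut-2-en-1-yl)-2H-chromen-6-yl]chromenylium tetrafluoroborate
Product: 16 (2R,4R)-4,2'-epoxy-4,6'-dihydroxy-5-methoxy-8-prenyl-6,7-(2,2-dimethylpyrano)flavan (CNP0170313.2), via pseudo-base 13 (not isolated), via (Z)-chalcone 14 (not isolated), via (2R)-flavanone 15 (not isolated)
Conditions: NaHCO3 (1.05 equiv), H2O (5 equiv), CH2Cl2–PhMe, −20 °C; then epi-quinine- or epi-quinidine-derived 3,5-bis(trifluoromethyl)phenyl thiourea (10 mol %, whichever pseudo-enantiomer gives (2R)-15), −20 °C, dark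
Reagents that add atoms: water O
Why: Buffered hydration of the chromenylium ion at C4 gives pseudo-base 13, which equilibrates with the (Z)-enone 14 as in the known flavylium network; the bifunctional cinchona thiourea (hydrogen bonds to the enone, quinuclidine to the A-ring phenol) should then steer the 6-endo-trig oxa-Michael addition of O1 to one face of C2 (organocatalytic asymmetric cyclisation of 2'-hydroxychalcones), which sets (2R), and in flavanone 15 the B-ring phenol can reach the C4 carbonyl only from the face that carries the aryl group, which fixes (4R) and locks the product against retro-Michael racemisation.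

Compound list
1 | 5-methoxyresorcinol (3,5-dihydroxyanisole) | COc1cc(O)cc(O)c1 | starting material
2 | 2,2,2-trichloro-1-(2,4-dihydroxy-6-methoxyphenyl)ethan-1-iminium chloride | COc1cc(O)cc(O)c1C(=[NH2+])C(Cl)(Cl)Cl.[Cl-] | intermediate
3 | 2,2,2-trichloro-1-(2,4-dihydroxy-6-methoxyphenyl)ethan-1-one | COc1cc(O)cc(O)c1C(=O)C(Cl)(Cl)Cl | intermediate
4 | methyl 2,4-dihydroxy-6-methoxybenzoate | COc1cc(O)cc(O)c1C(=O)OC | intermediate
5 | methyl 2,4-dihydroxy-6-methoxy-3-(3-methylbut-2-en-1-yl)benzoate | COc1cc(O)c(CC=C(C)C)c(O)c1C(=O)OC | intermediate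
6 | methyl 7-hydroxy-5-methoxy-2,2-dimethyl-8-(3-methylbut-2-en-1-yl)-2H-chromene-6-carboxylate | COC(=O)c1c(OC)c2C=CC(C)(C)Oc2c(CC=C(C)C)c1O | intermediate
7 | benzofuran-4-ol | Oc1cccc2occc12 | starting material
8 | 4-(1-ethoxyethoxy)benzofuran (racemic acetal) | CCOC(C)Oc1cccc2occc12 | intermediate
9 | lithium phenoxide of ester 6 | COC(=O)c1c(OC)c2C=CC(C)(C)Oc2c(CC=C(C)C)c1O[Li] | intermediate
10 | lithium 3-(1-ethoxyethoxy)-2-[(Z)-2-lithioethenyl]phenoxide | [Li]/C=C\c1c(O[Li])cccc1OC(C)OCC | intermediate
11 | 5-(1-ethoxyethoxy)-2-[7-hydroxy-5-methoxy-2,2-dimethyl-8-prenyl-2H-chromen-6-yl]-2H-chromen-2-ol (present as its lithium salt until the quench) | CCOC(C)Oc1cccc2OC(O)(C=Cc12)c1c(OC)c2C=CC(C)(C)Oc2c(CC=C(C)C)c1O | intermediate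
12 | 5-hydroxy-2-[7-hydroxy-5-methoxy-2,2-dimethyl-8-(3-methylbut-2-en-1-yl)-2H-chromen-6-yl]chromenylium tetrafluoroborate | Oc1cccc2[o+]c(ccc12)-c1c(OC)c2C=CC(C)(C)Oc2c(CC=C(C)C)c1O.F[B-](F)(F)F | intermediate
13 | 2-[7-hydroxy-5-methoxy-2,2-dimethyl-8-prenyl-2H-chromen-6-yl]-2H-chromene-2,5-diol (pseudo-base) | Oc1cccc2OC(O)(C=Cc12)c1c(OC)c2C=CC(C)(C)Oc2c(CC=C(C)C)c1O | intermediate
14 | (Z)-3-(2,6-dihydroxyphenyl)-1-[7-hydroxy-5-methoxy-2,2-dimethyl-8-prenyl-2H-chromen-6-yl]prop-2-en-1-one | O=C(/C=C\c1c(O)cccc1O)c1c(OC)c2C=CC(C)(C)Oc2c(CC=C(C)C)c1O | intermediate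
15 | (2R)-2-(2,6-dihydroxyphenyl)-5-methoxy-8,8-dimethyl-10-(3-methylbut-2-enyl)-2,3-dihydropyrano[3,2-g]chromen-4-one | COc1c2c(c(CC=C(C)C)c3c1C(=O)C[C@@H](O3)c1c(O)cccc1O)OC(C)(C)C=C2 | intermediate
16 | (2R,4R)-hemiketal of 15 (O2' bonded to C4, 4-OH free), CNP0170313.2 | COc1c2c(c(CC=C(C)C)c3c1[C@@]1(O)C[C@@H](O3)c3c(O)cccc3O1)OC(C)(C)C=C2 | target

Total step count: 7. Longest linear sequence: 6 steps (1, 2, 3, 4, 6, 7).

Steps most likely to fail

Step 6. The acylation may stall at the crowded, anionic salicylate or run on to the tertiary alcohol. The acetal may be cleaved by the arene radical anion before the furan ring opens. Surplus acid may cyclise the prenyl group onto the neighbouring phenol. The fallback sets out from 6 and 8 and comes back at 12. Ester 6 is reduced with DIBAL-H (−78 °C) to 7-hydroxy-5-methoxy-2,2-dimethyl-8-prenyl-2H-chromene-6-carbaldehyde F1, which MeLi converts into its lithium phenoxide F2. This far more reactive electrophile takes up 10 (made from 8 as in step 6) to give the (Z)-allylic alcohol F3. Dilute H3PO4 removes the acetal and closes the ring through O2' at the better stabilised allyl terminus C4, giving the 2-aryl-2H-chromen-5-ol F4. This is the established benzofuran-to-2H-chromene ring enlargement. Hydride abstraction from C2 of that chromene with trityl tetrafluoroborate (CH2Cl2, 0 °C) gives 12.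

Step 7. Facial selectivity may be poor because the enone is unactivated and crowded. An uncatalysed background addition may compete, and slow Z-to-E isomerisation may hold material back as the trans-chalcone. The fallback sets out from 12 and comes back at 16. Closure without a chiral catalyst (NaOAc, aqueous EtOH, 50 °C) gives the racemic hemiketal F5. This is then resolved kinetically by asymmetric transfer hydrogenation (Rh– or Ru–TsDPEN, HCO2H/Et3N). The catalyst enantiomer matched to the (2S)-ketone tautomer reduces it to the (2S,4S)-flavan-4-ol F6 and leaves 16, which is separated by chromatography.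

Step 3. O-alkylation, attack at C5 and double prenylation may erode the C3-selective alkylation. The fallback sets out from 4 and comes back at 5. The non-chelated 4-OH is alkylated with 3-chloro-3-methylbut-1-yne (K2CO3, KI, CuI cat., acetone) to give the 1,1-dimethylpropargyl ether F7. Lindlar semi-hydrogenation gives the 1,1-dimethylallyl ether F8. An aromatic Claisen rearrangement (PhNEt2, 130 °C) then transfers the group with allyl inversion, as a normal prenyl group, to C3. C3 is the ortho position favoured by bond fixation in the chelated salicylate, so this gives 5.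

Further compounds
F1 | step 6 | 7-hydroxy-5-methoxy-2,2-dimethyl-8-(3-methylbut-2-en-1-yl)-2H-chromene-6-carbaldehyde | O=Cc1c(OC)c2C=CC(C)(C)Oc2c(CC=C(C)C)c1O
F2 | step 6 | lithium phenoxide of F1 | O=Cc1c(OC)c2C=CC(C)(C)Oc2c(CC=C(C)C)c1O[Li]
F3 | step 6 | (Z)-3-[2-(1-ethoxyethoxy)-6-hydroxyphenyl]-1-[7-hydroxy-5-methoxy-2,2-dimethyl-8-prenyl-2H-chromen-6-yl]prop-2-en-1-ol | CCOC(C)Oc1cccc(O)c1/C=C\C(O)c1c(OC)c2C=CC(C)(C)Oc2c(CC=C(C)C)c1O
F4 | step 6 | 2-[7-hydroxy-5-methoxy-2,2-dimethyl-8-prenyl-2H-chromen-6-yl]-2H-chromen-5-ol | Oc1cccc2OC(C=Cc12)c1c(OC)c2C=CC(C)(C)Oc2c(CC=C(C)C)c1O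
F5 | step 7 | racemic hemiketal (rac-16) | COc1c2c(c(CC=C(C)C)c3c1C1(O)CC(O3)c3c(O)cccc3O1)OC(C)(C)C=C2
F6 | step 7 | (2S,4S)-2-(2,6-dihydroxyphenyl)-5-methoxy-8,8-dimethyl-10-prenyl-3,4-dihydro-2H-pyrano[3,2-g]chromen-4-ol | COc1c2c(c(CC=C(C)C)c3c1[C@@H](O)C[C@H](O3)c1c(O)cccc1O)OC(C)(C)C=C2
F7 | step 3 | methyl 2-hydroxy-6-methoxy-4-[(2-methylbut-3-yn-2-yl)oxy]benzoate | COc1cc(OC(C)(C)C#C)cc(O)c1C(=O)OC
F8 | step 3 | methyl 2-hydroxy-6-methoxy-4-[(2-methylbut-3-en-2-yl)oxy]benzoate | COc1cc(OC(C)(C)C=C)cc(O)c1C(=O)OC
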